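Minutes of the meeting. Late in the beta run, at 48.0 h, ring stood at 14 % of the solid substrate charged, and the meeting began from that reading.

| flask | solid substrate | activator | capture agent | temperature | remark | time |
|---|---|---|---|---|---|---|
| alpha | 0.17 M | 0.20 M | 0.060 M | 95 °C | run made earlier |  |
| beta | 0.38 M | 0.20 M | 0.060 M | 110 °C | run made earlier |  |
| red | 0.60 M | 0.200 M | 0.0600 M | 110 °C |  | 12 h |
| ochre | 0.20 M | 0.200 M | 0.0600 M | 110 °C |  | 50 h |

| run | time / h | ring / % |
|---|---|---|
| alpha | 8.00 | 0 |
| alpha | 20.0 | 0 |
| alpha | 40.0 | 5 |
| alpha | 96.0 | 13 |
| beta | 12.0 | 2 |
| beta | 25.0 | 7 |
| beta | 40.0 | 10 |
| beta | 48.0 | 14 |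

(each reading ± 1.5 percentage points)

- a species is counted by the solid substrate in it: one open dimer counts as two
- given per volume of solution although it is solid: solid substrate
- steps that have been proposed: starting material + activator -> activated form; solid substrate <-> starting material; capture agent + activated form -> trapped intermediate; activated form -> ring; starting material + activated form -> open dimer
- at the start none of the solid substrate is in solution
- what has only dissolved of solid substrate counts as not reacted

- which of the two ends with the higher amount of ring, in percent of the solid substrate charged ("neither" if they lie within 2 percentage points) (red / ochre / neither)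
- ring at the end, in percent of the solid substrate charged, red
- ring at the end, in percent of the solid substrate charged, ochre

I, taking the minutes, argued as follows. On the proposed steps, solid substrate dissolves to starting material. The activator turns that into the activated form, which closes to ring, is caught by capture agent, or meets starting material to give open dimer. Suppose dissolution is the fast step. Then the solution stays saturated while solid is left, and ring forms at zero order in the solid charged. The same ring per volume is then a smaller fraction of a larger charge.

So I scaled beta's late reading to ochre's charge and got 26.6 %. I called this the scaled yield: a reading in beta, times beta's charge, over the charge of the flask in hand. It belongs to 48.0 h, while ochre runs 50 h, and I let that gap stand. The scatter scales too, to 2.9 percentage points for ochre. For red, read at 12 h, beta's 2 % at 12.0 h scales to 1.27 %. I therefore committed to ochre ending higher than red, by 25 points against a margin of 2 points.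

The author of the forecast also named ochre, with red at 1.6 % (0.4 % to 3.5 %) and ochre at 20 % (12 % to 30 %). That ochre figure is lower than mine, and the author's ground was “substrate depletion and trapping”. The two figures stood apart when the meeting closed.

The flasks give 25.3 % for ochre and 0.914 % for red, so ochre ends higher.

    starting material + activator → activated form (k = 0.460 /M/h, Ea = 108 kJ/mol)
    solid substrate ⇌ starting material, rate k2*(cs2 - [starting material]) while solid is left; crystals form when [starting material] > cs2 (solubility = 0.0650 M, k = 0.420 /h)
    capture agent + activated form → trapped intermediate (k = 1.40 /M/h, Ea = 87.0 kJ/mol)
    activated form → ring (k = 0.0330 /h, Ea = 117 kJ/mol)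
    starting material + activated form → open dimer (k = 0.0170 /M/h, Ea = 103 kJ/mol)
    (constants at 110 °C)

Ochre has converted 72.5 % of its solid substrate, red 7.40 %. The scaled yield of 26.6 % lies 1.3 points above ochre's result. Now take red again, read later at 50 h. Beta's 14 % from 48.0 h, scaled to red's charge, gives 8.87 %. Red at that time holds 8.44 % of ring.

(The data were computed with constants of no real substance; scatter was added.)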